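## Retrosynthetic overview

1. Feature: the single carbocycle is numbered C1 (methylene-bearing), C2, C3, C4 (acetoxy-bearing), C5 (gem-dimethyl) and C6 (chain-bearing). In it C4–O is tied through C3 and C2 to C1=CH2, a homoallylic alcohol array. A cyclopropane C1–C2–C3 with a CH2SiMe3 group on C1 can hand this array to a C4 aldehyde.
2. Disconnection 1: the C(sp3)–C(sp2) bond between the ring CH2CH2 stub and the first trisubstituted alkene. It is made by Negishi coupling of an alkylzinc iodide and a C19 E-2-iodoalkene built from farnesyl bromide, so the polyene arrives only after ring closure.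
3. Disconnection 2: C3–C4, by Lewis-acid opening of the silylmethylcyclopropane onto the neopentyl aldehyde. This closes the only ring of the target and sets C4 from C6.
4. Disconnection 3: the cyclopropane comes from a 2-substituted allylsilane (Simmons–Smith). The allylsilane comes from an α-substituted γ-butyrolactone (double Me3SiCH2 addition, Peterson elimination).
5. Disconnection 4: C6 is set by Evans allylation of the 2,2-dimethylsuccinyl imide. Order of rings: lactone (temporary), cyclopropane (temporary), cyclohexane.

Key step: step 10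

Assumption: the ring numbering C1–C6 of the overview is used throughout, and commercial (2E,6E)-farnesyl bromide is taken to be geometrically pure.

## Route

Step 1
Reactants: 1 2,2-dimethylsuccinic anhydride; 2 (4S)-4-benzyl-1,3-oxazolidin-2-one
Product: 4 4-[(4S)-4-benzyl-2-oxo-1,3-oxazolidin-3-yl]-2,2-dimethyl-4-oxobutanoic acid, via N-lithio oxazolidinone 3 (not isolated)
Conditions: 2, n-BuLi, THF, −78 °C; then 1, −78 → 0 °C; 1 M HCl work-up
Reagents that add atoms: none
Why: Acylation of a lithiated oxazolidinone by a cyclic anhydride, in which the bulky nitrogen nucleophile should open 1 at the carbonyl next to CH2 rather than at the one shielded by the gem-dimethyl group, so that the auxiliary sits on the future C1 and the future C4 stays as the free acid.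

Step 2
Reactants: 4 imide acid
Product: 5 tert-butyl 4-[(4S)-4-benzyl-2-oxo-1,3-oxazolidin-3-yl]-2,2-dimethyl-4-oxobutanoate
Conditions: Cl3CC(=NH)OtBu (2 equiv), CH2Cl2–cyclohexane, rt
Reagents that add atoms: tert-butyl 2,2,2-trichloroacetimidate, CC(C)(C)OC(=N)C(Cl)(Cl)Cl
Why: Trichloroacetimidate O-tert-butylation transfers the alkyl group to the carboxyl oxygen, so crowding at the acyl carbon is irrelevant, no strong acid that could return the imide acid to the anhydride is present, and the pivalate-type tert-butyl ester is inert to the enolate and organocerium steps that follow.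

Step 3
Reactants: 5 imide ester; 6 allyl iodide
Product: 8 tert-butyl (3S)-3-{[(4S)-4-benzyl-2-oxo-1,3-oxazolidin-3-yl]carbonyl}-2,2-dimethylhex-5-enoate, via sodium Z-enolate 7 (not isolated)
Conditions: NaN(SiMe3)2 (1.1 equiv), THF, −78 °C; 6 (5 equiv), −78 → −40 °C
Reagents that add atoms: none
Why: Evans asymmetric alkylation, in which the chelated sodium Z-enolate is shielded on one face by the benzyl group of the (S)-auxiliary, so that allyl iodide should enter from the other face and set C6 with the spatial arrangement of the target (descriptor S here because the imide carbonyl outranks C5).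

Step 4
Reactants: 8 allylated imide
Product: 11 tert-butyl 2-methyl-2-[(3S)-2-oxooxolan-3-yl]propanoate, via aldehyde 9 (not isolated), via hydroxy imide 10 (not isolated)
Conditions: O3, CH2Cl2–MeOH, −78 °C; NaBH4, −78 → 0 °C, then rt; aq NH4Cl
Reagents that add atoms: ozone, [O-][O+]=O
Why: Ozonolysis with reductive NaBH4 work-up shortens the allyl group to the CH2CH2O stub, and the primary alkoxide then attacks the activated imide carbonyl in a 5-exo-trig lactonisation that releases the auxiliary from a hindered acyl group without an external nucleophile and leaves C6 untouched.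

Step 5
Reactants: 11 lactone ester; 12 (trimethylsilyl)methylmagnesium chloride
Product: 14 tert-butyl (3S)-5-hydroxy-2,2-dimethyl-3-[3-(trimethylsilyl)prop-1-en-2-yl]pentanoate, via bis(silylmethyl) carbinol 13 (not isolated)
Conditions: 12 (5 equiv), anhydrous CeCl3 (5 equiv), THF, −78 °C → rt; aq NH4Cl; then SiO2, CH2Cl2, rt
Reagents that add atoms: none
Why: CeCl3-mediated double addition of the silylmethyl Grignard reagent to a lactone followed by Peterson elimination is the standard conversion of an ester carbonyl into a 2-substituted allylsilane, the weakly basic organocerium reagent should spare the C6–H, and the tert-butyl ester on quaternary C5 should not react.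

Step 6
Reactants: 14 hydroxy ester
Product: 15 (3S)-2,2-dimethyl-3-[3-(trimethylsilyl)prop-1-en-2-yl]pentane-1,5-diol
Conditions: LiAlH4, THF, 0 °C → reflux; aqueous NaOH work-up
Reagents that add atoms: none
Why: LiAlH4 ester reduction is placed here because only hydroxyl and allylsilane groups are present, so the forcing conditions that the hindered tert-butyl ester needs do no harm, and any δ-lactone formed by transesterification converges on the same diol.

Step 7
Reactants: 15 diol
Product: 16 (3S)-5-[(tert-butyldiphenylsilyl)oxy]-2,2-dimethyl-3-[3-(trimethylsilyl)prop-1-en-2-yl]pentan-1-ol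
Conditions: TBDPSCl (1.05 equiv), imidazole, CH2Cl2, −20 → 0 °C
Reagents that add atoms: tert-butyl(chloro)diphenylsilane, CC(C)(C)[Si](Cl)(c1ccccc1)c1ccccc1
Why: Sterically controlled monosilylation, since the bulky chlorosilane should react at the unhindered primary hydroxyl of the stub far faster than at the neopentyl C4 hydroxyl.

Step 8
Reactants: 16 allylsilane alcohol; 17 diiodomethane
Product: 18 (3S)-5-[(tert-butyldiphenylsilyl)oxy]-2,2-dimethyl-3-{1-[(trimethylsilyl)methyl]cyclopropyl}pentan-1-ol
Conditions: Et2Zn (4 equiv), 17 (8 equiv), CH2Cl2, 0 °C → rt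
Reagents that add atoms: none
Why: Furukawa variant of the Simmons–Smith cyclopropanation, for which the electron-rich 1,1-disubstituted alkene of an allylsilane is a good substrate, the =CH2 terminus is open to the zinc carbenoid, and no stereocentre arises because C2 and C3 are both CH2.

Step 9
Reactants: 18 cyclopropane alcohol
Product: 19 (3S)-5-[(tert-butyldiphenylsilyl)oxy]-2,2-dimethyl-3-{1-[(trimethylsilyl)methyl]cyclopropyl}pentanal
Conditions: nPr4N[RuO4] (5 mol %), NMO, 4 Å molecular sieves, CH2Cl2, rt
Reagents that add atoms: none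
Why: Ley–Griffith oxidation under neutral conditions takes the neopentyl alcohol to the non-enolisable aldehyde without acid that could open the silylmethylcyclopropane.

Step 10
Reactants: 19 cyclopropyl aldehyde
Product: 21 (1S,3R)-3-{2-[(tert-butyldiphenylsilyl)oxy]ethyl}-2,2-dimethyl-4-methylidenecyclohexan-1-ol, via trichlorotitanium alkoxide 20 (not isolated)
Conditions: TiCl4 (1.1 equiv), 2,6-di-tert-butyl-4-methylpyridine (0.3 equiv), CH2Cl2 (0.01 M), −78 → −40 °C; aq NaHCO3
Reagents that add atoms: none
Why: Proposed new method: TiCl4 binds the non-enolisable C4 aldehyde, a cyclopropane CH2 (C3) attacks the carbonyl carbon with the electrons of the C1–C3 bond, which σ-conjugation with the adjacent C–Si bond lifts in energy, positive charge grows at C1 (tertiary and β to silicon), and chloride takes the silyl group so that C1=CH2 and the titanium alkoxide 20 result. The closest known reaction types are the intermolecular Lewis-acid homoallylation of acid chlorides, acetals and aldehydes by (cyclopropylmethyl)silanes and (cyclopropylmethyl)stannanes and the intramolecular Hosomi–Sakurai cyclisation of allylsilane aldehydes, whereas ring closure by a silylmethylcyclopropane onto a carbonyl group is not documented. The six-membered ring C1–C6 is closed at C3–C4, exo with respect to the C=O bond and endo with respect to the breaking C1–C3 bond, through an array of C4, C5, C6, C1 and C3 shaped like the five-membered ring of a bicyclo[3.1.0]hexane that widens to the cyclohexane as C1–C3 breaks. C4 is the only new stereocentre and should be controlled by C6 through a chair-like array that keeps the C6 side chain and the titanium-bound oxygen equatorial, which gives the cis (4S,6R) alcohol. The step needs regioselective cleavage of a bond to C1 and a single ring size, and the substrate secures both, since the two diastereotopic ring CH2 groups lead to the same product, only a cation at C1 is stabilised by silicon, and the five-membered closure open to the parent allylsilane is not available. It also needs chemoselectivity, secured by the absence of any alkene, by the weakly coordinating TBDPS ether and by the hindered pyridine that traps adventitious acid before it can open the cyclopropane or move the new alkene, while the C5 gem-dimethyl group favours the folded reactive conformer.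

Step 11
Reactants: 21 cis alcohol
Product: 22 (1S,3R)-3-{2-[(tert-butyldiphenylsilyl)oxy]ethyl}-2,2-dimethyl-4-methylidenecyclohexyl acetate
Conditions: Ac2O, pyridine, DMAP (cat.), CH2Cl2, rt
Reagents that add atoms: acetic anhydride, CC(=O)OC(C)=O
Why: DMAP-catalysed acetylation of the equatorial secondary alcohol is done before desilylation so that the two hydroxyl groups are never free together.

Step 12
Reactants: 22 acetate silyl ether
Product: 23 (1S,3R)-3-(2-hydroxyethyl)-2,2-dimethyl-4-methylidenecyclohexyl acetate
Conditions: Bu4NF, AcOH (1 equiv each), THF, rt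
Reagents that add atoms: none
Why: Fluoride cleavage of the silyl ether, buffered by AcOH so that the medium stays non-basic and the acetate neither migrates nor hydrolyses.

Step 13
Reactants: 23 acetate alcohol
Product: 24 (1S,3R)-3-(2-iodoethyl)-2,2-dimethyl-4-methylidenecyclohexyl acetate
Conditions: I2, PPh3, imidazole, CH2Cl2, 0 °C → rt
Reagents that add atoms: iodine, II
Why: Appel-type iodination converts the primary alcohol by SN2 displacement of the oxyphosphonium group under near-neutral conditions that spare the acetate and the exocyclic alkene.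

Step 14
Reactants: 25 1-(trimethylsilyl)propyne; 26 (2E,6E)-farnesyl bromide
Product: 28 trimethyl[(5E,9E)-6,10,14-trimethylpentadeca-5,9,13-trien-1-yn-1-yl]silane, via lithiated silylpropyne 27 (not isolated)
Conditions: 25, n-BuLi, THF, −78 → −20 °C; 26, −78 °C → rt
Reagents that add atoms: none
Why: Alkylation of the propargylic lithium reagent of a 1-silylpropyne by a primary allylic bromide, in which the silyl group blocks the acetylenic terminus and SN2 attack at CH2Br keeps both E alkenes.

Step 15
Reactants: 28 silyl enyne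
Product: 29 (5E,9E)-6,10,14-trimethylpentadeca-5,9,13-trien-1-yne
Conditions: K2CO3 (cat.), MeOH–THF, rt
Reagents that add atoms: none
Why: Base-catalysed methanolysis of the alkynyl C–Si bond (protodesilylation) leaves the trisubstituted alkenes untouched.

Step 16
Reactants: 29 terminal alkyne
Product: 31 (6E,10E)-7,11,15-trimethylhexadeca-6,10,14-trien-2-yne, via lithium acetylide 30 (not isolated)
Conditions: n-BuLi, THF, −78 °C; MeI, −78 °C → rt
Reagents that add atoms: iodomethane, CI
Why: Deprotonation of the terminal alkyne and SN2 methylation of the lithium acetylide.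

Step 17
Reactants: 31 methyl alkyne
Product: 33 (2E,6E,10E)-2-iodo-7,11,15-trimethylhexadeca-2,6,10,14-tetraene, via alkenylzirconocene chloride 32 (not isolated)
Conditions: Cp2Zr(H)Cl (2 equiv), THF, 50 °C; I2, THF, −78 → 0 °C
Reagents that add atoms: iodine, II
Why: Hydrozirconation–iodinolysis, in which syn addition of Zr–H to the alkyne is faster than to trisubstituted alkenes, excess reagent equilibrates zirconium to the less hindered methyl-bearing carbon, and iodinolysis with retention should give the E 2-iodoalkene.

Step 18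
Reactants: 24 alkyl iodide; 33 alkenyl iodide
Product: 35 (1S,3R)-2,2-dimethyl-4-methylidene-3-[(3E,7E,11E)-3,8,12,16-tetramethylheptadeca-3,7,11,15-tetraen-1-yl]cyclohexyl acetate (CNP0286444.1), via alkylzinc iodide 34 (not isolated)
Conditions: 24, Zn dust (activated by BrCH2CH2Br and Me3SiCl), LiCl, THF, 40 °C; then 33, PdCl2(dppf) (5 mol %), THF, rt → 45 °C
Reagents that add atoms: none
Why: Direct zinc insertion into the primary iodide tolerates the acetate, and Negishi coupling through zerovalent palladium generated from PdCl2(dppf) joins C(sp3) to C(sp2) with retention of the alkene geometry, the wide-bite-angle ligand favouring reductive elimination over β-hydride elimination.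

## Compound list

1 | 2,2-dimethylsuccinic anhydride | CC1(C)CC(=O)OC1=O | starting material
2 | (4S)-4-benzyl-1,3-oxazolidin-2-one | O=C1N[C@@H](Cc2ccccc2)CO1 | starting material
3 | N-lithio-(4S)-4-benzyl-1,3-oxazolidin-2-one | [Li]N1[C@@H](Cc2ccccc2)COC1=O | intermediate
4 | 4-[(4S)-4-benzyl-2-oxo-1,3-oxazolidin-3-yl]-2,2-dimethyl-4-oxobutanoic acid | OC(=O)C(C)(C)CC(=O)N1[C@@H](Cc2ccccc2)COC1=O | intermediate
5 | tert-butyl 4-[(4S)-4-benzyl-2-oxo-1,3-oxazolidin-3-yl]-2,2-dimethyl-4-oxobutanoate | CC(C)(C)OC(=O)C(C)(C)CC(=O)N1[C@@H](Cc2ccccc2)COC1=O | intermediate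
6 | allyl iodide | C=CCI | starting material
7 | sodium (Z)-enolate of 5 | CC(C)(C)OC(=O)C(C)(C)/C=C(\[O-])N1[C@@H](Cc2ccccc2)COC1=O.[Na+] | intermediate
8 | tert-butyl (3S)-3-{[(4S)-4-benzyl-2-oxo-1,3-oxazolidin-3-yl]carbonyl}-2,2-dimethylhex-5-enoate | CC(C)(C)OC(=O)C(C)(C)[C@H](CC=C)C(=O)N1[C@@H](Cc2ccccc2)COC1=O | intermediate
9 | tert-butyl (3S)-3-{[(4S)-4-benzyl-2-oxo-1,3-oxazolidin-3-yl]carbonyl}-2,2-dimethyl-5-oxopentanoate | CC(C)(C)OC(=O)C(C)(C)[C@H](CC=O)C(=O)N1[C@@H](Cc2ccccc2)COC1=O | intermediate
10 | tert-butyl (3S)-3-{[(4S)-4-benzyl-2-oxo-1,3-oxazolidin-3-yl]carbonyl}-5-hydroxy-2,2-dimethylpentanoate | CC(C)(C)OC(=O)C(C)(C)[C@H](CCO)C(=O)N1[C@@H](Cc2ccccc2)COC1=O | intermediate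
11 | tert-butyl 2-methyl-2-[(3S)-2-oxooxolan-3-yl]propanoate | CC(C)(C)OC(=O)C(C)(C)[C@@H]1CCOC1=O | intermediate
12 | (trimethylsilyl)methylmagnesium chloride | C[Si](C)(C)C[Mg]Cl | starting material
13 | tert-butyl (3S)-5-hydroxy-3-[2-hydroxy-1,3-bis(trimethylsilyl)propan-2-yl]-2,2-dimethylpentanoate | CC(C)(C)OC(=O)C(C)(C)[C@H](CCO)C(O)(C[Si](C)(C)C)C[Si](C)(C)C | intermediate
14 | tert-butyl (3S)-5-hydroxy-2,2-dimethyl-3-[3-(trimethylsilyl)prop-1-en-2-yl]pentanoate | CC(C)(C)OC(=O)C(C)(C)[C@H](CCO)C(=C)C[Si](C)(C)C | intermediate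
15 | (3S)-2,2-dimethyl-3-[3-(trimethylsilyl)prop-1-en-2-yl]pentane-1,5-diol | OCC(C)(C)[C@H](CCO)C(=C)C[Si](C)(C)C | intermediate
16 | (3S)-5-[(tert-butyldiphenylsilyl)oxy]-2,2-dimethyl-3-[3-(trimethylsilyl)prop-1-en-2-yl]pentan-1-ol | OCC(C)(C)[C@H](CCO[Si](c1ccccc1)(c1ccccc1)C(C)(C)C)C(=C)C[Si](C)(C)C | intermediate
17 | diiodomethane | ICI | starting material
18 | (3S)-5-[(tert-butyldiphenylsilyl)oxy]-2,2-dimethyl-3-{1-[(trimethylsilyl)methyl]cyclopropyl}pentan-1-ol | OCC(C)(C)[C@H](CCO[Si](c1ccccc1)(c1ccccc1)C(C)(C)C)C1(C[Si](C)(C)C)CC1 | intermediate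
19 | (3S)-5-[(tert-butyldiphenylsilyl)oxy]-2,2-dimethyl-3-{1-[(trimethylsilyl)methyl]cyclopropyl}pentanal (key-step precursor) | O=CC(C)(C)[C@H](CCO[Si](c1ccccc1)(c1ccccc1)C(C)(C)C)C1(C[Si](C)(C)C)CC1 | intermediate
20 | trichlorotitanium alkoxide of 21 | C=C1CC[C@H](O[Ti](Cl)(Cl)Cl)C(C)(C)[C@@H]1CCO[Si](c1ccccc1)(c1ccccc1)C(C)(C)C | intermediate
21 | (1S,3R)-3-{2-[(tert-butyldiphenylsilyl)oxy]ethyl}-2,2-dimethyl-4-methylidenecyclohexan-1-ol (key-step product, cis) | C=C1CC[C@H](O)C(C)(C)[C@@H]1CCO[Si](c1ccccc1)(c1ccccc1)C(C)(C)C | intermediate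
22 | (1S,3R)-3-{2-[(tert-butyldiphenylsilyl)oxy]ethyl}-2,2-dimethyl-4-methylidenecyclohexyl acetate | C=C1CC[C@H](OC(C)=O)C(C)(C)[C@@H]1CCO[Si](c1ccccc1)(c1ccccc1)C(C)(C)C | intermediate
23 | (1S,3R)-3-(2-hydroxyethyl)-2,2-dimethyl-4-methylidenecyclohexyl acetate | C=C1CC[C@H](OC(C)=O)C(C)(C)[C@@H]1CCO | intermediate
24 | (1S,3R)-3-(2-iodoethyl)-2,2-dimethyl-4-methylidenecyclohexyl acetate | C=C1CC[C@H](OC(C)=O)C(C)(C)[C@@H]1CCI | intermediate
25 | 1-(trimethylsilyl)propyne | CC#C[Si](C)(C)C | starting material
26 | (2E,6E)-farnesyl bromide | BrC/C=C(\C)CC/C=C(\C)CCC=C(C)C | starting material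
27 | [3-(trimethylsilyl)prop-2-yn-1-yl]lithium | [Li]CC#C[Si](C)(C)C | intermediate
28 | trimethyl[(5E,9E)-6,10,14-trimethylpentadeca-5,9,13-trien-1-yn-1-yl]silane | C[Si](C)(C)C#CCC/C=C(\C)CC/C=C(\C)CCC=C(C)C | intermediate
29 | (5E,9E)-6,10,14-trimethylpentadeca-5,9,13-trien-1-yne | C#CCC/C=C(\C)CC/C=C(\C)CCC=C(C)C | intermediate
30 | lithium acetylide of 29 | [Li]C#CCC/C=C(\C)CC/C=C(\C)CCC=C(C)C | intermediate
31 | (6E,10E)-7,11,15-trimethylhexadeca-6,10,14-trien-2-yne | CC#CCC/C=C(\C)CC/C=C(\C)CCC=C(C)C | intermediate
32 | chlorobis(cyclopentadienyl)[(2E,6E,10E)-7,11,15-trimethylhexadeca-2,6,10,14-tetraen-2-yl]zirconium | Cl[Zr](C1C=CC=C1)(C1C=CC=C1)/C(C)=C/CC/C=C(\C)CC/C=C(\C)CCC=C(C)C | intermediate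
33 | (2E,6E,10E)-2-iodo-7,11,15-trimethylhexadeca-2,6,10,14-tetraene | I/C(C)=C/CC/C=C(\C)CC/C=C(\C)CCC=C(C)C | intermediate
34 | {2-[(1R,3S)-3-acetoxy-2,2-dimethyl-6-methylidenecyclohexyl]ethyl}zinc iodide | C=C1CC[C@H](OC(C)=O)C(C)(C)[C@@H]1CC[Zn]I | intermediate
35 | (1S,3R)-2,2-dimethyl-4-methylidene-3-[(3E,7E,11E)-3,8,12,16-tetramethylheptadeca-3,7,11,15-tetraen-1-yl]cyclohexyl acetate | C=C1CC[C@H](OC(C)=O)C(C)(C)[C@@H]1CC/C(C)=C/CC/C=C(\C)CC/C=C(\C)CCC=C(C)C | target

## Step count and risks

Total steps: 18. Longest linear sequence: 14 (steps 1–13 and 18). Steps 14–17 build the side chain in parallel.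

**1. Step 10 (key step).**
- What may go wrong: the silyl-activated cyclopropane bond may be too weak a nucleophile for the front-side geometry that the short tether imposes. Proton- or chloride-induced opening of the cyclopropane with loss of silicon may then outrun C–C bond formation. Facial selectivity at the carbonyl may also be poor.
- Fallback: known chemistry, setting out from 16 and coming back at 21.
- Oxidation of 16 (Dess–Martin periodinane, pyridine) would give the allylsilane aldehyde F1.
- Corey–Chaykovsky methylenation (Me3SI, NaH, DMSO–THF) would give the terminal epoxide F2 as a mixture at the oxirane carbon.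
- BF3·OEt2 (CH2Cl2, −78 °C) would then trigger an epoxy-allylsilane cyclisation. The alkene terminus (C2) opens the oxirane at its unhindered CH2 (C3), because C4 is neopentyl. The ring is thus closed at C2–C3 instead of C3–C4.
- This would give 21 beside its C4 epimer, the trans alcohol F3. Oxidation of the mixture would give the ketone F4. NaBH4 reduction with axial hydride delivery, as in 2,2-dimethylcyclohexanones of the terpenoid series, should converge on the equatorial alcohol 21.
- The same oxidation–reduction pair also corrects poor facial selectivity in step 10 itself.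

**2. Step 5.**
- What may go wrong: the second addition may stall at a carbonyl flanked by the C6 methine and the quaternary C5. The intermediate α-silyl ketone may enolise. The liberated alkoxide may attack the ester while organometallic reagent is still present.
- Fallback: it sets out from 11 and comes back at 16.
- One equivalent of MeLi (THF, −78 °C) would add once to the lactone to give the hydroxy methyl ketone F5, in equilibrium with its lactol.
- TBDPSCl and imidazole would trap the open form as the silyl ether ketone F6.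
- Kinetic deprotonation at the methyl group (KN(SiMe3)2, −78 °C) and PhNTf2 would give the terminal enol triflate F7.
- Kumada coupling with 12 under Pd(PPh3)4 would give the allylsilane ester F8, and iBu2AlH reduction of the ester would give 16.

**3. Step 3.**
- What may go wrong: SN2 alkylation of an enolate carbon next to a quaternary centre may be slower than thermal breakdown of the sodium enolate. Warming to force conversion may erode the facial selectivity.
- Fallback: it sets out from 5 and comes back at 8.
- Boron enolate bromination (Bu2BOTf, iPr2NEt, CH2Cl2, −78 °C, then NBS) would give the α-bromo imide F9.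
- A chelation-controlled Keck-type radical allylation follows (Bu3SnCH2CH=CH2, MgBr2·OEt2, Et3B, air, CH2Cl2, −78 °C). It forms the same C–C bond through a planar radical that is less sensitive to the neighbouring quaternary carbon. The magnesium-chelated auxiliary shields the same face as in the enolate.

## Further compounds

F1 | step 10 | (3S)-5-[(tert-butyldiphenylsilyl)oxy]-2,2-dimethyl-3-[3-(trimethylsilyl)prop-1-en-2-yl]pentanal | O=CC(C)(C)[C@H](CCO[Si](c1ccccc1)(c1ccccc1)C(C)(C)C)C(=C)C[Si](C)(C)C
F2 | step 10 | tert-butyl({(3S)-4-methyl-4-[(2R)-oxiran-2-yl]-3-[3-(trimethylsilyl)prop-1-en-2-yl]pentyl}oxy)diphenylsilane (formed with its oxirane epimer; the epimer leading to 21 is drawn) | O1C[C@H]1C(C)(C)[C@H](CCO[Si](c1ccccc1)(c1ccccc1)C(C)(C)C)C(=C)C[Si](C)(C)C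
F3 | step 10 | (1R,3R)-3-{2-[(tert-butyldiphenylsilyl)oxy]ethyl}-2,2-dimethyl-4-methylidenecyclohexan-1-ol (trans alcohol) | C=C1CC[C@@H](O)C(C)(C)[C@@H]1CCO[Si](c1ccccc1)(c1ccccc1)C(C)(C)C
F4 | step 10 | (3R)-3-{2-[(tert-butyldiphenylsilyl)oxy]ethyl}-2,2-dimethyl-4-methylidenecyclohexan-1-one | C=C1CCC(=O)C(C)(C)[C@@H]1CCO[Si](c1ccccc1)(c1ccccc1)C(C)(C)C
F5 | step 5 | tert-butyl (3S)-3-acetyl-5-hydroxy-2,2-dimethylpentanoate | CC(C)(C)OC(=O)C(C)(C)[C@H](CCO)C(C)=O
F6 | step 5 | tert-butyl (3S)-3-acetyl-5-[(tert-butyldiphenylsilyl)oxy]-2,2-dimethylpentanoate | CC(C)(C)OC(=O)C(C)(C)[C@H](CCO[Si](c1ccccc1)(c1ccccc1)C(C)(C)C)C(C)=O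
F7 | step 5 | tert-butyl (3S)-5-[(tert-butyldiphenylsilyl)oxy]-2,2-dimethyl-3-{1-[(trifluoromethanesulfonyl)oxy]ethenyl}pentanoate | CC(C)(C)OC(=O)C(C)(C)[C@H](CCO[Si](c1ccccc1)(c1ccccc1)C(C)(C)C)C(=C)OS(=O)(=O)C(F)(F)F
F8 | step 5 | tert-butyl (3S)-5-[(tert-butyldiphenylsilyl)oxy]-2,2-dimethyl-3-[3-(trimethylsilyl)prop-1-en-2-yl]pentanoate | CC(C)(C)OC(=O)C(C)(C)[C@H](CCO[Si](c1ccccc1)(c1ccccc1)C(C)(C)C)C(=C)C[Si](C)(C)C
F9 | step 3 | tert-butyl (3S)-4-[(4S)-4-benzyl-2-oxo-1,3-oxazolidin-3-yl]-3-bromo-2,2-dimethyl-4-oxobutanoate | CC(C)(C)OC(=O)C(C)(C)[C@H](Br)C(=O)N1[C@@H](Cc2ccccc2)COC1=O
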